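## Structural features

Target 34 is an ent-labdane diterpenoid: a trans-fused decalin (ring A = C1–C5, C10; ring B = C5–C10) bearing at C9 a five-carbon chain (C11–C15, methyl C16) with an E trisubstituted olefin at C13=C14 and a primary allylic acetate at C15. Ring A carries the gem-dimethyl carbon C4 and a cis 2,3-diol, both hydroxyls on the face opposite the angular methyl C20 (C2–OH equatorial, C3–OH axial and neopentyl); ring B carries the trisubstituted olefin C7=C8 with methyl C17. The five stereocentres form two contiguous groups, C2–C3 and C5–C10–C9, separated by C4; C10 is quaternary and sits between C5 and C9, and H5 and H9 lie on the face opposite C20. Fragile groups are the allylic acetate (base, hydride, ionisation), the two trisubstituted olefins (acid can move C7=C8 to the tetrasubstituted C8=C9 position; electrophilic oxidants attack both) and the cis-diol. The real difficulty is ring A and its junction: two fully substituted carbons (C4 and C10) flanking C5, the axial C3 hydroxyl beside C4, and a C9 stereocentre that is allylic to a non-conjugated olefin. The key step exploits that C4 with its two methyls is attached to C5 of a methylcyclohexene: ring B plus C4 is the carvone skeleton, whose isopropenyl group becomes C4 by taking up one hydrogen atom and one bond to the oxygen-bearing C3. The C5 configuration of 34 is that of (S)-carvone (1); (R)-carvone would lead to the enantiomeric skeleton.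

## Logic of the disconnections

34 to 33 and 32. The C15 O–acyl bond and, behind it, the C15 O–Si bond are cut. The allylic acetate would not survive enolate formation or a borohydride, so it is placed last; this leaves 33 and then 32, in which C15 is masked by a robust silyl ether. The forward demand is acylation of the primary allylic hydroxyl of 33 in the presence of two secondary ones.

32 to 31, 29 and 28. The C3–H bond of the axial carbinol is cut (to 31), then the C2–O bond (to 29), then the C3 carbonyl is returned to the carbinol of 28. C2 is the only enolisable position of 29, and the new C2 centre answers to the axial C20 together with the axial C4 methyl. Ring A is thereby reduced to a single oxygen at C3, which is what the ring closure leaves there. The forward demands are an oxidant that arrives anti to C20 and a hydride that takes the equatorial trajectory.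

28 to 25 and 24. The C9–H bond is cut with transposition of the olefin from C7=C8 to C8=C9 and return of an oxygen to C7 (25); the C7–H and C3–H bonds are then cut to give 24. A stereocentre at C9 beside a non-conjugated olefin is most safely set by suprafacial hydrogen delivery from C7, so C9 is made trigonal. The gain is one stereocentre fewer and a conjugated enone. The forward demand is a C7 hydroxyl syn to C20 and a displacement with clean inversion.

24 to 23, then to 13 and 20. The C7 carbonyl is transposed back to a tertiary C9 carbinol (23) and the C9–C11 bond is cut. C9 is the carbonyl carbon of a carvone-type enone and so the natural electrophile, and the cut is convergent: it separates the fourteen-carbon bicycle 13 from the complete side chain 20. The forward demands are 1,2-addition to a ketone flanked by a quaternary carbon, and a chromium oxidant that transposes the allylic alcohol and oxidises the free C3 hydroxyl in the same flask, so that C3 needs no protecting group.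

13 to 10. The C3–C4 bond is cut and ring A is opened. C4 is a gem-dimethyl carbon on C5, so it can be a tertiary radical born from an isopropenyl group; C3 carries oxygen, so it can be an aldehyde acceptor. The cut removes a ring, the quaternary C4 and the C3 stereocentre and leaves a monocycle with two stereocentres. The forward step must put the hydrogen atom on the isopropenyl terminus only, close 6-exo on the aldehyde faster than the radical is reduced, and trap the alkoxy radical.

10 to 9, 7, 4 and 1. The aldehyde is traced through 9 to the terminal olefin of 7; then the C1–C10 bond (to 4 and 5) and the C10–C20 bond (to 1 and 2) are cut. Both are enolate alkylations at the α′ carbon of 1, and the order methyl first, chain second fixes C10, because the second electrophile enters anti to the isopropenyl group. The route is thus brought back to commercial 1, 2 and 5, with the C5 centre of 1 controlling C10. The forward demand is hydroboration of the monosubstituted olefin of 7 in the presence of the isopropenyl group and the enone.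

20 to 19, 18, 17, 15 and 14. The iodide is traced to alcohol 19 and its doubly silylated form 18; in 17 the C14–C15 and C13–C16 bonds are cut across the former triple bond of 15, the silyl ether of 14. Syn carbometalation of a terminal alkyne is the surest source of the E trisubstituted olefin, and the chain collapses to the four-carbon alkyne 14. The forward demands are methyl delivery to the internal alkyne carbon and two silyl ethers of unequal lability, so that only the C11 oxygen becomes iodide.

## Other disconnections considered

Alternative 1: The cut is at C1–C10 and C9–C11, with ring B taken from (1S,5S)-(−)-verbenone A1, whose bridgeheads map onto C5 and C7 and whose gem-dimethyl bridge is C4.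
- Forward key step: a CuBr·SMe2-catalysed 1,4-addition of an organomagnesium reagent carrying C1–C3 (C3 masked as a dioxolane) would place that chain on C10 anti to the bridge. The enolate would then be alkylated at C9 by an iodide analogous to 20, giving ketone A2. No ring is formed.
- In favour: two C–C bonds and the quaternary C10 arise in one operation with the correct sense relative to C5. All of ring B and C4 come from one terpene. The side chain is present from the start, so the four steps the chosen plan spends on C9 (steps 11–14) would not be needed; on this point Alternative 1 is the better plan.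
- Against: the same facial bias that sets C10 puts the side chain anti to the bridge, that is trans to C20. A2 is therefore the C9 epimer of what 34 needs and would have to be corrected by equilibration beside the C8 carbonyl after the bridge is cut, with no assurance where that equilibrium lies.
- Against: alkylation of a hindered magnesium enolate next to a new quaternary carbon with an unactivated primary iodide is slow.
- Against: the cyclobutane must still be cleaved under Lewis acid in the presence of an acetal, an allylic silyl ether and a trisubstituted olefin.
- Against: C8 still lacks its methyl and the C7=C8 olefin, and commercial A1 is often not enantiopure.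
- Against: ring A must still be closed at C3–C4, the very bond the chosen key step makes.
- Comparison: on structure the two plans are equal in taking ring B and C4 from a monoterpene, but 1 already has the C8 methyl and the C9 carbonyl. On mechanism the formation of A2 is polar and at least as predictable as the radical closure, but it defers the central problem. On step economy, bridge cleavage, C8 methylation, C9 correction, ring A closure and the ring A oxidation sequence would remain, so no saving over 14 linear steps is to be expected.

Alternative 2: The cut is at C5–C10 and C8–C9, opening both rings to triene A4, assembled from (R)-pantolactone A3, which supplies C4 with both methyls and C3 with its oxygen in the configuration of 34.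
- Forward key step: on heating, the E enoate of A4 would add across the 2-silyloxydiene (ester endo, tether arranged for trans fusion) to give decalin A5.
- In favour: both rings and C5, C9 and C10 are made in one step. The 2,3-diol arrives protected from the chiral pool, so steps 15–17 of the chosen plan and their facial-selectivity risk disappear, and the final acetylation would meet no free diol; on both points Alternative 2 is better. The use of a cheap chiral-pool compound is equal.
- Against: the dienophile is a β,β-disubstituted enoate that must form a quaternary carbon, and the diene terminus C5 is neopentyl, so reactivity is low.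
- Against: the required transition state is one of several, and only the acetonide stereocentres in the tether select the π face.
- Against: C2 must be set during assembly of A4, which also needs three defined olefins (E enoate, E,Z diene) and so a long linear preparation.
- Against: after A5 the C7 oxygen must be removed regioselectively into the C7=C8 olefin, and the C11 ester must be extended by four carbons with an E trisubstituted olefin next to the hindered C9.
- Comparison: on structure Alternative 2 handles ring A better and ring B and the side chain worse. On mechanism the cycloaddition is stereospecific in olefin geometry, a better-defined relation between C9 and C10 than any stepwise closure if it proceeds, but its rate and face selectivity are the open questions, whereas the chosen plan fixes C5 and C10 by two alkylations before ring closure. On step economy, triene assembly plus the later adjustments would probably exceed the chosen sequence.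

Alternative 3: The cut is at C9–C10 with ring A taken as a phenol: substrate A6 carries an allylsilane whose C7 stereocentre (S, E olefin, as required for an anti-SE2′ closure through a chair) is the only source of chirality.
- Forward key step: anodic two-electron oxidation of the phenolate would give a phenoxonium ion that C9 attacks at C10 (para to oxygen) with loss of silicon, closing ring B and giving dienone A7.
- In favour: ring B is complete in one step, with the C7=C8 olefin, C17, the C9 and C10 centres and the whole side chain, and the oxidant is the electrode. On ring B this is better than the chosen plan.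
- Against: ring A arrives as a cross-conjugated dienone with one C4 methyl. The second methyl, the C5 hydrogen trans to C20 and both hydroxyls remain to be introduced.
- Against: a reductive methylation of the C4=C5 enone with dissolving metal would threaten the allylic silyl ether and the C1=C2 enone, and the two enone halves must be told apart.
- Against: the axial C3 hydroxyl problem is the same as in the chosen plan.
- Against: A6 needs its own asymmetric synthesis, chirality transfer can leak through syn or boat pathways, and the anode must spare two electron-rich olefins.
- Comparison: on structure Alternative 3 buys ring B cheaply and pays on ring A, whereas the chosen plan has C4, C5, C10 and the C3 oxygen in place after step 5. On mechanism a cationic closure onto a phenoxonium ion is as defensible as the radical closure. On step economy it would be similar or longer.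

Key step: step 5

Assumption: centres that are erased later (C6 of 4, C3 of 13 and 25, C9 of 23) are drawn as the epimer expected to predominate; the other epimer would react on in the same way.

## Route

Step 1
Reactants: 1 (S)-(+)-carvone; 2 iodomethane
Product: 4 (5S,6R)-6-methylcarvone (methyl trans to isopropenyl; minor 6S epimer carried along), via lithium dienolate 3 (not isolated)
Conditions: LiN(i-Pr)2, THF, −78 °C; MeI, −78 → 0 °C
Reagents that add atoms: iodomethane (2), CI
Why: Kinetic deprotonation takes the α′ proton at C6 and the cross-conjugated enolate is C-methylated (enolate alkylation); the new centre is flattened again in step 2, so its configuration does not matter.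

Step 2
Reactants: 4 6-methylcarvone; 5 allyl bromide
Product: 7 (5R,6R)-6-allyl-6-methylcarvone (allyl trans to isopropenyl), via lithium enolate 6 (not isolated)
Conditions: LiN(i-Pr)2, THF, −78 °C; allyl bromide, DMPU, −78 → 0 °C
Reagents that add atoms: allyl bromide (5), C=CCBr
Why: Enolate alkylation creating the quaternary carbon (future C10); the allyl group should enter the planar enolate on the face away from the adjacent isopropenyl group, leaving the methyl cis and the chain trans to it, which is the trans ring fusion in latent form.

Step 3
Reactants: 7 6-allyl-6-methylcarvone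
Product: 9 (5R,6R)-6-(3-hydroxypropyl)-2,6-dimethyl-5-(prop-1-en-2-yl)cyclohex-2-en-1-one, via trialkylborane 8 (not isolated)
Conditions: Sia2BH (BH3·THF + 2-methylbut-2-ene), THF, 0 °C; NaBO3·4H2O, H2O, 23 °C
Reagents that add atoms: sodium perborate tetrahydrate, [Na+].[Na+].O[B-]1(O)OO[B-](O)(O)OO1
Why: Anti-Markovnikov hydroboration–oxidation; the bulky dialkylborane should take the monosubstituted vinyl group well ahead of the 1,1-disubstituted isopropenyl group and the hindered conjugated ketone, and perborate avoids the enone epoxidation that alkaline H2O2 could cause.

Step 4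
Reactants: 9 primary alcohol
Product: 10 3-[(1R,6R)-1,3-dimethyl-2-oxo-6-(prop-1-en-2-yl)cyclohex-3-en-1-yl]propanal
Conditions: Dess–Martin periodinane, CH2Cl2, 23 °C
Reagents that add atoms: none
Why: Dess–Martin oxidation of the primary alcohol under near-neutral conditions, which should spare both olefins and avoid aldol reactions of the keto aldehyde.

Step 5
Reactants: 10 keto aldehyde
Product: 13 trans-decalin enone (C9 ketone; C7=C8; C3–OH equatorial and syn to C20), via C4 tertiary radical 11 (not isolated), via C3 alkoxy radical 12 (not isolated)
Conditions: Fe(acac)3 (30 mol %), PhSiH3, EtOH/(CH2OH)2, 60 °C, degassed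
Reagents that add atoms: none
Why: The trivalent iron hydride formed from Fe(acac)3, PhSiH3 and ethanol transfers a hydrogen atom to the CH2 terminus of the isopropenyl group and gives the tertiary C4 radical 11 (metal-hydride hydrogen-atom transfer of the Mukaiyama type). Radical 11 adds to the aldehyde carbon C3 in a 6-exo-trig closure on C=O that forms the C3–C4 bond and ring A through a chair whose C5–C10 edge is already fixed with the chain equatorial. The alkoxy radical 12 is reduced by divalent iron and protonated by the alcohol solvent, which pulls the reversible addition forward. The closest known reaction type is the Fe(acac)3/PhSiH3 reductive cyclisation of olefins onto tethered ketone and aldehyde carbonyls, supported by the classical tin-hydride cyclisations of alkyl radicals onto aldehydes. C3 is the only new stereocentre; the chair with the forming C–O bond equatorial should favour the alcohol syn to C20, and either epimer is acceptable because C3 passes through a ketone in steps 12 and 15. The selectivity needed is hydrogen-atom transfer to the electron-rich 1,1-disubstituted olefin and not to the enone, secured by the polarity of the iron hydride and by the fact that the enone offers the C4 radical only a four-membered closure. C5 and C10 are untouched, so the trans ring fusion set in step 2 is carried into 13.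

Step 6
Reactants: 14 but-3-yn-1-ol
Product: 15 tert-butyl(but-3-yn-1-yloxy)dimethylsilane
Conditions: TBSCl, imidazole, DMF, 23 °C
Reagents that add atoms: tert-butyldimethylsilyl chloride, CC(C)(C)[Si](C)(C)Cl
Why: Standard silylation of a primary alcohol; the silyl ether marks the oxygen that will later become the C11 iodide.

Step 7
Reactants: 15 silyl ether of but-3-yn-1-ol
Product: 17 (2E)-5-[(tert-butyldimethylsilyl)oxy]-3-methylpent-2-en-1-ol, via alkenyldimethylalane 16 (not isolated)
Conditions: Me3Al, Cp2ZrCl2 (20 mol %), CH2Cl2, 0 → 23 °C; n-BuLi, THF, −30 °C; (CH2O)n, 23 °C; aq. HCl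
Reagents that add atoms: trimethylaluminium, C[Al](C)C; paraformaldehyde (as formaldehyde), C=O
Why: Negishi zirconium-catalysed carboalumination adds methyl and aluminium syn across the terminal alkyne with methyl on the internal carbon, so the olefin is E; the derived aluminate is hydroxymethylated by formaldehyde with retention of geometry.

Step 8
Reactants: 17 allylic alcohol
Product: 18 bis-silyl ether (C15–O–SiPh2t-Bu; C11–O–SiMe2t-Bu)
Conditions: TBDPSCl, imidazole, DMF, 23 °C
Reagents that add atoms: tert-butyldiphenylsilyl chloride, CC(C)(C)[Si](Cl)(c1ccccc1)c1ccccc1
Why: Silylation of the allylic alcohol with the more acid-stable silyl group, chosen to outlast t-BuLi, chromium, borohydride, Mitsunobu and enolate conditions.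

Step 9
Reactants: 18 bis-silyl ether
Product: 19 (3E)-5-[(tert-butyldiphenylsilyl)oxy]-3-methylpent-3-en-1-ol
Conditions: PPTS (cat.), EtOH, 40 °C
Reagents that add atoms: none
Why: Mild acid alcoholysis removes the primary tert-butyldimethylsilyl ether far faster than the tert-butyldiphenylsilyl ether, a routinely used lability difference.

Step 10
Reactants: 19 homoallylic alcohol
Product: 20 tert-butyl{[(2E)-5-iodo-3-methylpent-2-en-1-yl]oxy}diphenylsilane
Conditions: I2, PPh3, imidazole, CH2Cl2, 0 → 23 °C
Reagents that add atoms: iodine, II
Why: Appel-type iodination of a primary alcohol through its alkoxyphosphonium salt; the olefin geometry is not involved.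

Step 11
Reactants: 13 trans-decalin enone; 20 side-chain iodide
Product: 23 C9 tertiary allylic alcohol (3,9-diol; C9–OH syn to C20), via alkyllithium 21 (not isolated), via alkylcerium dichloride 22 (not isolated)
Conditions: 20 (2.5 equiv), t-BuLi, Et2O, −78 °C; CeCl3, THF, −78 °C; then 13, −78 → −40 °C; aq. NH4Cl
Reagents that add atoms: none
Why: Lithium–iodine exchange and transmetalation give a weakly basic organocerium reagent whose 1,2-addition to hindered enones is well established; one equivalent is spent on the free C3 hydroxyl, and the C9 carbinol centre (attack expected anti to the axial C20) is erased in step 12.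

Step 12
Reactants: 23 tertiary allylic alcohol
Product: 24 ene-dione (C3 ketone; C7 ketone conjugated with C8=C9)
Conditions: [C5H5NH][CrO3Cl], 4 Å molecular sieves, CH2Cl2, 23 °C
Reagents that add atoms: pyridinium chlorochromate, [O-][Cr](=O)(=O)Cl.c1cc[nH+]cc1
Why: Dauben–Babler oxidative 1,3-transposition moves the allylic oxygen function from C9 to C7 (the C7 oxygen is delivered by chromium) and the olefin to C8=C9, while the same reagent oxidises the secondary C3 alcohol, so C3 needs no protecting group.

Step 13
Reactants: 24 ene-dione
Product: 25 allylic diol (C7–OH and C3–OH both syn to C20; C8=C9)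
Conditions: NaBH4, CeCl3·7H2O, MeOH/THF, −78 → −20 °C
Reagents that add atoms: none
Why: Luche 1,2-reduction; axial hydride attack at C7 from the face opposite C20 should give the pseudo-equatorial alcohol syn to C20, the configuration step 14 needs, and the C3 ketone is reduced along with it to the equatorial alcohol, which is harmless because step 15 re-oxidises it.

Step 14
Reactants: 25 allylic diol
Product: 28 C7=C8 olefin with H9 anti to C20 (C3–OH free; C15 silyl ether), via Mitsunobu adduct 26 (not isolated), via allylic diazene 27 (not isolated)
Conditions: IPNBSH (2-O2NC6H4SO2NHN=CMe2), PPh3, DEAD, THF, 0 → 23 °C; CF3CH2OH/H2O, 23 °C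
Reagents that add atoms: none
Why: Reductive 1,3-transposition of an allylic alcohol: the Mitsunobu displacement inverts C7 and puts nitrogen on the face anti to C20, hydrolysis and loss of sulfinic acid give the monoalkyl diazene, and its retro-ene loss of N2 delivers hydrogen to C9 on that same face while the olefin moves to C7=C8; the neopentyl C3 hydroxyl cannot be displaced and should remain a spectator.

Step 15
Reactants: 28 C3 alcohol
Product: 29 C3 ketone
Conditions: Dess–Martin periodinane, CH2Cl2, 23 °C
Reagents that add atoms: none
Why: Dess–Martin oxidation of the hindered secondary alcohol; the reagent does not touch trisubstituted olefins or the silyl ether.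

Step 16
Reactants: 29 C3 ketone
Product: 31 2-hydroxy-3-ketone (C2–OH equatorial and anti to C20), via potassium enolate 30 (not isolated)
Conditions: KN(SiMe3)2, THF, −78 °C; 2-(phenylsulfonyl)-3-phenyloxaziridine, −78 °C; aq. NH4Cl
Reagents that add atoms: 2-(benzenesulfonyl)-3-phenyloxaziridine, O=S(=O)(N1OC1c1ccccc1)c1ccccc1
Why: Davis enolate hydroxylation; C2 is the only enolisable position, and the oxaziridine should approach the enolate anti to the axial C20 and axial C4 methyl, giving the equatorial C2 hydroxyl, while an oxaziridine does not epoxidise the two olefins.

Step 17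
Reactants: 31 2-hydroxy-3-ketone
Product: 32 2,3-cis-diol (C3–OH axial; both hydroxyls anti to C20; C15 silyl ether)
Conditions: LiBH(s-Bu)3, THF, −78 °C; NaOH, H2O2, 0 °C
Reagents that add atoms: none
Why: Bulky trialkylborohydride reduction; the reagent avoids the axial trajectory (1,3-diaxial hydrogens at C1 and C5) and attacks equatorially, which places the C3 hydroxyl axial and cis to the C2 hydroxyl.

Step 18
Reactants: 32 diol silyl ether
Product: 33 triol (2,3,15-triol)
Conditions: Bu4NF, THF, 23 °C; aq. NH4Cl
Reagents that add atoms: none
Why: Fluoride cleavage of the primary allylic silyl ether; nothing else in the molecule is fluoride- or base-sensitive at this stage.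

Step 19
Reactants: 33 triol
Product: 34 ent-2α,3α-dihydroxylabda-7,13E-dien-15-yl acetate (target)
Conditions: AcCl (1.1 equiv), 2,4,6-collidine, CH2Cl2, −78 °C
Reagents that add atoms: acetyl chloride, CC(Cl)=O
Why: Low-temperature acylation with acetyl chloride and a hindered pyridine base discriminates primary from secondary alcohols; the C3 hydroxyl is axial and neopentyl and the C2 hydroxyl is secondary, so the primary allylic C15 hydroxyl should be acetylated alone.

## Compound list

1 | (S)-(+)-carvone | CC1=CC[C@@H](CC1=O)C(C)=C | starting material
2 | iodomethane | CI | starting material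
3 | lithium dienolate of 1 (not isolated) | CC1=CC[C@@H](C=C1O[Li])C(C)=C | intermediate
4 | (5S,6R)-2,6-dimethyl-5-(prop-1-en-2-yl)cyclohex-2-en-1-one (6-methylcarvone, methyl trans to isopropenyl) | O=C1C(C)=CC[C@H](C(C)=C)[C@H]1C | intermediate
5 | allyl bromide | C=CCBr | starting material
6 | lithium enolate of 4 (not isolated) | CC1=CC[C@@H](C(C)=C1O[Li])C(C)=C | intermediate
7 | (5R,6R)-2,6-dimethyl-6-(prop-2-en-1-yl)-5-(prop-1-en-2-yl)cyclohex-2-en-1-one (allyl trans to isopropenyl) | O=C1C(C)=CC[C@H](C(C)=C)[C@@]1(C)CC=C | intermediate
8 | alkylbis(3-methylbutan-2-yl)borane from 7 (not isolated) | O=C1C(C)=CC[C@H](C(C)=C)[C@@]1(C)CCCB(C(C)C(C)C)C(C)C(C)C | intermediate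
9 | (5R,6R)-6-(3-hydroxypropyl)-2,6-dimethyl-5-(prop-1-en-2-yl)cyclohex-2-en-1-one | O=C1C(C)=CC[C@H](C(C)=C)[C@@]1(C)CCCO | intermediate
10 | 3-[(1R,6R)-1,3-dimethyl-2-oxo-6-(prop-1-en-2-yl)cyclohex-3-en-1-yl]propanal | O=C1C(C)=CC[C@H](C(C)=C)[C@@]1(C)CCC=O | intermediate
11 | C4 tertiary radical from 10 (not isolated) | O=C1C(C)=CC[C@H]([C](C)C)[C@@]1(C)CCC=O | intermediate
12 | C3 alkoxy radical of the closed decalin (not isolated) | O=C1C(C)=CC[C@@H]2C(C)(C)[C@H]([O])CC[C@@]12C | intermediate
13 | 6-hydroxy-2,5,5,8a-tetramethyl-4a,5,6,7,8,8a-hexahydronaphthalen-1(4H)-one, trans-fused, hydroxyl cis to the 8a-methyl (labdane numbering: C9 ketone, C7=C8, C3–OH) | O=C1C(C)=CC[C@@H]2C(C)(C)[C@H](O)CC[C@@]12C | intermediate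
14 | but-3-yn-1-ol | C#CCCO | starting material
15 | tert-butyl(but-3-yn-1-yloxy)dimethylsilane | C#CCCO[Si](C)(C)C(C)(C)C | intermediate
16 | (E)-alkenyldimethylalane from 15 (not isolated) | C[Al](C)/C=C(\C)CCO[Si](C)(C)C(C)(C)C | intermediate
17 | (2E)-5-[(tert-butyldimethylsilyl)oxy]-3-methylpent-2-en-1-ol | OC/C=C(\C)CCO[Si](C)(C)C(C)(C)C | intermediate
18 | (2E)-1-[(tert-butyldiphenylsilyl)oxy]-5-[(tert-butyldimethylsilyl)oxy]-3-methylpent-2-ene | CC(C)(C)[Si](C)(C)OCC/C(C)=C/CO[Si](c1ccccc1)(c1ccccc1)C(C)(C)C | intermediate
19 | (3E)-5-[(tert-butyldiphenylsilyl)oxy]-3-methylpent-3-en-1-ol | OCC/C(C)=C/CO[Si](c1ccccc1)(c1ccccc1)C(C)(C)C | intermediate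
20 | tert-butyl{[(2E)-5-iodo-3-methylpent-2-en-1-yl]oxy}diphenylsilane | ICC/C(C)=C/CO[Si](c1ccccc1)(c1ccccc1)C(C)(C)C | intermediate
21 | alkyllithium from 20 (not isolated) | [Li]CC/C(C)=C/CO[Si](c1ccccc1)(c1ccccc1)C(C)(C)C | intermediate
22 | alkylcerium dichloride from 21 (not isolated) | Cl[Ce](Cl)CC/C(C)=C/CO[Si](c1ccccc1)(c1ccccc1)C(C)(C)C | intermediate
23 | C9 tertiary allylic alcohol: 3,9-dihydroxy, C7=C8, C13=C14 (E), 15-silyloxy; C9–OH and C3–OH syn to C20 | O[C@]1(CC/C(C)=C/CO[Si](c3ccccc3)(c3ccccc3)C(C)(C)C)C(C)=CC[C@@H]2C(C)(C)[C@H](O)CC[C@@]12C | intermediate
24 | ene-dione: C3 ketone, C7 ketone, C8=C9, 15-silyloxy | O=C1C[C@@H]2C(C)(C)C(=O)CC[C@@]2(C)C(CC/C(C)=C/CO[Si](c3ccccc3)(c3ccccc3)C(C)(C)C)=C1C | intermediate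
25 | allylic diol: C7–OH and C3–OH syn to C20, C8=C9, 15-silyloxy | O[C@@H]1C[C@@H]2C(C)(C)[C@H](O)CC[C@@]2(C)C(CC/C(C)=C/CO[Si](c3ccccc3)(c3ccccc3)C(C)(C)C)=C1C | intermediate
26 | Mitsunobu adduct: C7 N-(2-nitrobenzenesulfonyl)-N′-isopropylidenehydrazide, nitrogen anti to C20 (not isolated) | CC(C)=NN([C@H]1C[C@@H]2C(C)(C)[C@H](O)CC[C@@]2(C)C(CC/C(C)=C/CO[Si](c3ccccc3)(c3ccccc3)C(C)(C)C)=C1C)S(=O)(=O)c1ccccc1[N+](=O)[O-] | intermediate
27 | C7 allylic diazene (not isolated) | N=N[C@H]1C[C@@H]2C(C)(C)[C@H](O)CC[C@@]2(C)C(CC/C(C)=C/CO[Si](c3ccccc3)(c3ccccc3)C(C)(C)C)=C1C | intermediate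
28 | 3-hydroxy-ent-labda-7,13E-dien-15-yl tert-butyldiphenylsilyl ether (C3–OH syn to C20; H9 and H5 anti to C20) | CC(C)(C)[Si](c3ccccc3)(c3ccccc3)OC/C=C(\C)CC[C@@H]1C(C)=CC[C@@H]2C(C)(C)[C@H](O)CC[C@@]12C | intermediate
29 | 3-oxo-ent-labda-7,13E-dien-15-yl tert-butyldiphenylsilyl ether | CC(C)(C)[Si](c3ccccc3)(c3ccccc3)OC/C=C(\C)CC[C@@H]1C(C)=CC[C@@H]2C(C)(C)C(=O)CC[C@@]12C | intermediate
30 | potassium C2=C3 enolate of 29 (not isolated) | CC(C)(C)[Si](c3ccccc3)(c3ccccc3)OC/C=C(\C)CC[C@@H]1C(C)=CC[C@@H]2C(C)(C)C(O[K])=CC[C@@]12C | intermediate
31 | 2-hydroxy-3-oxo compound (C2–OH equatorial, anti to C20) | CC(C)(C)[Si](c3ccccc3)(c3ccccc3)OC/C=C(\C)CC[C@@H]1C(C)=CC[C@@H]2C(C)(C)C(=O)[C@@H](O)C[C@@]12C | intermediate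
32 | 2,3-cis-diol (both hydroxyls anti to C20), 15-silyl ether | CC(C)(C)[Si](c3ccccc3)(c3ccccc3)OC/C=C(\C)CC[C@@H]1C(C)=CC[C@@H]2C(C)(C)[C@@H](O)[C@@H](O)C[C@@]12C | intermediate
33 | ent-labda-7,13E-diene-2α,3α,15-triol | OC/C=C(\C)CC[C@@H]1C(C)=CC[C@@H]2C(C)(C)[C@@H](O)[C@@H](O)C[C@@]12C | intermediate
34 | ent-2α,3α-dihydroxylabda-7,13E-dien-15-yl acetate (CNP0280580.2) | CC(=O)OC/C=C(\C)CC[C@@H]1C(C)=CC[C@@H]2C(C)(C)[C@@H](O)[C@@H](O)C[C@@]12C | target

## Step count and least certain steps

Total: 19 steps. Longest linear sequence: 14 steps (1–5, then 11–19; the side-chain branch 6–10, then 11–19 is equally long).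

Step 5 (key step). The addition of 11 to the aldehyde is reversible, so 12 may reopen and 11 may be reduced, which would amount to hydrogenation of the isopropenyl group. The aldehyde may also be reduced or acetalised by silane and alcohol, or lose its formyl hydrogen to the radical. Fallback, from 10 back to 13: Markovnikov addition of HBr (HBr in AcOH, 0 °C) to the isopropenyl group would give the tertiary bromide F1, and Bu3SnH with AIBN in benzene at 80 °C (slow addition) would generate the same C4 radical in a chain process in which the alkoxy radical is trapped rapidly by the tin hydride, a long-established way to close rings onto aldehydes.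

Step 14. The Mitsunobu displacement at the hindered C7 carbinol, flanked by a tetrasubstituted olefin, may be slow and give way to elimination to a diene or to unproductive activation of the C3 hydroxyl. Any loss of facial selectivity in step 13 would also appear here as epimerisation at C9. Fallback, from 25 back to 28: selective formylation of the allylic hydroxyl (acetic formic anhydride, pyridine, −40 °C) would give the C7 formate F2. Heating F2 with Pd(OAc)2 and n-Bu3P in dioxane would ionise it on the face opposite the formate and transfer hydride from palladium to the more substituted terminus C9 on that same face, giving the same configuration at C9 with loss of CO2.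

Step 17. Facial selectivity may be poor: the axial C4 methyl flanks the equatorial trajectory, and axial attack would give the trans diequatorial diol, which cannot be inverted at the neopentyl C3. Fallback, from 13 back to 32, making the diol by cis-dihydroxylation before any electron-rich olefin is present:
- Oxidation of 13 (Dess–Martin periodinane) would give the diketone F3.
- KN(SiMe3)2 and PhNTf2 would convert the C3 ketone, the only one with an α-hydrogen, into the enol triflate F4.
- Pd(OAc)2/PPh3 with HCO2H/Bu3N would reduce it to the C2=C3 olefin F5.
- OsO4 (cat.) with N-methylmorpholine N-oxide should add to this isolated cis olefin from the face opposite C20 and the axial C4 methyl, leaving the electron-poor enone, to give the diol F6.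
- 2,2-Dimethoxypropane and PPTS would protect it as the acetonide F7.
- Steps 11–14 would then be repeated on F7: organocerium addition to the tertiary alcohol F8, pyridinium chlorochromate to the transposed enone F9, NaBH4/CeCl3 to the allylic alcohol F10, and the diazene rearrangement to the olefin F11.
- Aqueous acetic acid would remove the acetonide and return to 32.

Step 19. Over-acylation at the equatorial C2 hydroxyl, or acetyl migration within the triol, would lower selectivity for the primary position. Fallback, from 33 back to 34: 2,2-dimethoxypropane and PPTS would tie up the cis-diol as the acetonide alcohol F12, Ac2O/pyridine would give the acetonide acetate F13, and aqueous acetic acid at 40 °C would release 34.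

## Further compounds

F1 | step 5 | 3-[(1R)-6-(2-bromopropan-2-yl)-1,3-dimethyl-2-oxocyclohex-3-en-1-yl]propanal (bromide trans to the chain as in 10) | O=C1C(C)=CC[C@H](C(C)(C)Br)[C@@]1(C)CCC=O
F2 | step 14 | C7 formate of 25 | O=CO[C@@H]1C[C@@H]2C(C)(C)[C@H](O)CC[C@@]2(C)C(CC/C(C)=C/CO[Si](c3ccccc3)(c3ccccc3)C(C)(C)C)=C1C
F3 | step 17 | C3,C9 diketone from 13 | O=C1C(C)=CC[C@@H]2C(C)(C)C(=O)CC[C@@]12C
F4 | step 17 | C2=C3 enol triflate | O=C1C(C)=CC[C@@H]2C(C)(C)C(OS(=O)(=O)C(F)(F)F)=CC[C@@]12C
F5 | step 17 | C2=C3 olefin of the decalin enone | O=C1C(C)=CC[C@@H]2C(C)(C)C=CC[C@@]12C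
F6 | step 17 | 2,3-cis-diol of the decalin enone (hydroxyls anti to C20) | O=C1C(C)=CC[C@@H]2C(C)(C)[C@@H](O)[C@@H](O)C[C@@]12C
F7 | step 17 | 2,3-acetonide of F6 | O=C1C(C)=CC[C@@H]2C(C)(C)[C@@H](O3)[C@@H](OC3(C)C)C[C@@]12C
F8 | step 17 | C9 tertiary allylic alcohol, acetonide series | O[C@]1(CC/C(C)=C/CO[Si](c4ccccc4)(c4ccccc4)C(C)(C)C)C(C)=CC[C@@H]2C(C)(C)[C@@H](O3)[C@@H](OC3(C)C)C[C@@]12C
F9 | step 17 | C7 enone (C8=C9), acetonide series | O=C1C[C@@H]2C(C)(C)[C@@H](O3)[C@@H](OC3(C)C)C[C@@]2(C)C(CC/C(C)=C/CO[Si](c4ccccc4)(c4ccccc4)C(C)(C)C)=C1C
F10 | step 17 | C7 allylic alcohol (syn to C20), acetonide series | O[C@@H]1C[C@@H]2C(C)(C)[C@@H](O3)[C@@H](OC3(C)C)C[C@@]2(C)C(CC/C(C)=C/CO[Si](c4ccccc4)(c4ccccc4)C(C)(C)C)=C1C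
F11 | step 17 | 2,3-acetonide of 32 | CC(C)(C)[Si](c4ccccc4)(c4ccccc4)OC/C=C(\C)CC[C@@H]1C(C)=CC[C@@H]2C(C)(C)[C@@H](O3)[C@@H](OC3(C)C)C[C@@]12C
F12 | step 19 | 2,3-acetonide of 33 | OC/C=C(\C)CC[C@@H]1C(C)=CC[C@@H]2C(C)(C)[C@@H](O3)[C@@H](OC3(C)C)C[C@@]12C
F13 | step 19 | 2,3-acetonide of 34 | CC(=O)OC/C=C(\C)CC[C@@H]1C(C)=CC[C@@H]2C(C)(C)[C@@H](O3)[C@@H](OC3(C)C)C[C@@]12C
A1 | alternative 1 | (1S,5S)-(−)-verbenone | CC1=CC(=O)[C@H]2C[C@@H]1C2(C)C
A2 | alternative 1 | bicyclo[3.1.1]heptan-2-one with quaternary C10 (methyl, dioxolanylethyl chain) and the side chain on C9, both chains anti to the gem-dimethyl bridge (C9 epimeric to 34) | C[C@]1(CCC3OCCO3)[C@@H](CC/C(C)=C/CO[Si](C)(C)C(C)(C)C)C(=O)[C@H]2C[C@@H]1C2(C)C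
A3 | alternative 2 | (R)-pantolactone | CC1(C)COC(=O)[C@@H]1O
A4 | alternative 2 | triene: E enoate, C2,C3 acetonide, E,Z 2-silyloxydiene | COC(=O)/C=C(\C)C[C@@H]1OC(C)(C)O[C@@H]1C(C)(C)/C=C/C(O[Si](C)(C)C(C)(C)C)=C/C
A5 | alternative 2 | trans-decalin with C2,C3 acetonide, C7 silyl enol ether, C8 methyl and C11 methyl ester | COC(=O)[C@@H]1[C@H](C)C(O[Si](C)(C)C(C)(C)C)=C[C@@H]2C(C)(C)[C@@H](O3)[C@@H](OC3(C)C)C[C@@]12C
A6 | alternative 3 | 2,4-dimethyl-3-substituted phenol carrying the (S)-configured E allylsilane and the side chain | Cc1ccc(O)c(C)c1C[C@H]([Si](C)(C)C)/C(C)=C/CC/C(C)=C/CO[Si](C)(C)C(C)(C)C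
A7 | alternative 3 | ring A cross-conjugated dienone (C3 ketone, one C4 methyl) with ring B and side chain complete | CC(C)(C)[Si](C)(C)OC/C=C(\C)CC[C@@H]1C(C)=CCC2=C(C)C(=O)C=C[C@@]12C
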